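The runs are calculated from invented constants; scatter was added.

You charge 1.8 M of starting material against 1.80 M of reagent, with 90 mM of free catalyst. Neither is in excess, so the ceiling you reckon with is 100 percent of the charge, and the question is how far each set-up gets towards it.

| flask | starting material | reagent | free catalyst | remark | time |
|---|---|---|---|---|---|
| epsilon | 1.8 M | 1.8 M | 90 mM | run made earlier |  |
| gamma | 0.90 M | 1.8 M | 90 mM | run made earlier |  |
| eta | 1.4 M | 1.8 M | 90 mM | run made earlier |  |
| south-east | 1.8 M | 1.80 M | 90 mM | everything together in a closed stirred flask, run for 2.5 d | 2.5 d |
| north | 1.8 M | 1.80 M | 90 mM | one stirred flow tank at steady state, fed with the mixture as stated, mean residence time 7.50 d |  |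
| south-west | 1.8 M (fed, over 1.25 d) | 1.80 M | 90 mM | all but starting material at the start; starting material goes in evenly over 1.25 d, the run ends at 2.5 d | 2.5 d |
| west | 1.8 M | 1.80 M | 90 mM | a single well-mixed tank run continuously and read at steady state, 2.5 d in it on average |  |

| run | time / h | product / % |
|---|---|---|
| epsilon | 3.00 | 2.8 |
| epsilon | 5.00 | 6.4 |
| epsilon | 10.0 | 13.1 |
| epsilon | 20.0 | 25.5 |
| epsilon | 40.0 | 44.6 |
| gamma | 10.0 | 22.1 |
| gamma | 20.0 | 42.2 |
| gamma | 30.0 | 59.5 |
| gamma | 40.0 | 72.1 |
| gamma | 50.0 | 81.9 |
| eta | 4.00 | 5.4 |
| eta | 8.00 | 13.0 |
| eta | 15.0 | 24.1 |
| eta | 25.0 | 37.9 |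
| eta | 50.0 | 64.1 |

(readings scatter by 0.5 percentage points)

- the stated concentrations are those of everything mixed, before any reaction; amounts are the same in each set-up
- the feed brings no volume worth counting
- the earlier runs were made in a closed, stirred flask

1. the set-up with the highest amount of product at the outlet or at the end, in percent of the starting material put in ("none" if the first two lie within 2 percentage points) (south-east / north / south-west / west / none)
2. amount of product at the outlet or at the end, in percent of the starting material put in, south-east
3. amount of product at the outlet or at the end, in percent of the starting material put in, north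
4. amount of product at the outlet or at the end, in percent of the starting material put in, south-west
5. amount of product at the outlet or at the end, in percent of the starting material put in, west

Climb the time scales from the fastest. At the bottom sits a short start-up: the epsilon run makes 2.8 % in its first 3.00 h, then 3.6 percentage points in the next 2.00 h. Next comes the early rate, 0.0236 M h⁻¹ in the epsilon run. The gamma run, on half the starting material, still reads 0.0199 M h⁻¹, so that rate barely follows the charge.

This gives the number to carry, the charge time: the hours the whole charge would take at the early epsilon rate, 76.3 h. On this scale the south-west dose, over 30 h, is short, and it arrives at 0.0600 M h⁻¹, faster than the early rate, so starting material piles up in that flask. A stay of 60 h is somewhat shorter, and the north stay of 180 h is longer.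

A steady tank balances, so its outlet percent equals stay over charge time (a Damköhler number) times the running share, which is the rate at outlet composition as a fraction of the early rate. Late in the epsilon run, near 35.1 %, I read a share of 72.9 %. If the rate keeps falling as the charge runs down, my own bound puts the west tank under 57.3 %. The north tank needs a share of just 24.3 % to pass that, so I expect it above.

The forecast picks north, with 62 % for south-east, 79 % for north, 56 % for south-west and 51 % for west: “The long-residence tank wins clearly”.

The flasks give 58.9 % for south-east, 75.3 % for north, 54.1 % for south-west and 47.9 % for west, so north wins.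

    starting material + free catalyst → catalyst intermediate A (k = 3.02 × 10⁻⁴ M⁻¹ s⁻¹)
    reagent + catalyst intermediate A ⇌ catalyst intermediate B (K = 1.27 M⁻¹, k = 1.18 × 10⁻⁴ M⁻¹ s⁻¹)
    catalyst intermediate B ⇌ released group + catalyst intermediate C (K = 4.73 M, k = 3.06 × 10⁻⁴ s⁻¹)
    catalyst intermediate C → free catalyst + product (k = 0.0198 s⁻¹)
    2 catalyst intermediate B → spent catalyst (k = 1.46 × 10⁻⁴ M⁻¹ s⁻¹)

Put the charge time back on the tanks. The west tank, with a stay worth 78.6 % of it, ran at a share of 60.9 %. The north tank, at 236 %, ran at 31.9 %, lower. Reagent stands at 0.428 M in the north tank; with the consumption of reagent taken away, north gives 89.3 % instead of 75.3 %, so that consumption is one part of the fall. With the back-mixing and the longer stay taken away together, north drops to 58.9 %, level with south-east at 58.9 %.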